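A slow leak feeds this flask: you charge the reagent into the second phase, and it meets starting material only after crossing, where it can also be lost.

    reagent in the reaction phase → decomposed reagent (k1 = 2.0 × 10⁻⁴ s⁻¹)
    starting material + reagent in the reaction phase → target (k2 = 0.0018 M⁻¹ s⁻¹)
    target ⇌ isomer of the product (K3 = 1.7, k3 = 3.1 × 10⁻⁴ s⁻¹)
    2 reagent in the reaction phase → self-condensation product (k4 = 0.0011 M⁻¹ s⁻¹)
    reagent in the reaction phase ⇌ reagent in the second phase, rate k5*([reagent in the reaction phase] - [reagent in the second phase]/K5) per volume of the first phase (K5 = 2.0, k5 = 2.9 × 10⁻⁴ s⁻¹)

starting material 0.088 M; reagent in the second phase 0.0968 M; time 2.5 h; volume of the second phase over the first 1.0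

- target at 2.5 h, in percent of the starting material charged
- the change that raises the amount of target at 2.5 h, in percent of the starting material charged most ("none" if none brings more than 2 percentage points) (south-east / south-west / none)
- amount of target at 2.5 h, in percent of the starting material charged, after south-west

- a doubled species enters its step squared and goes two at a time
- in the second phase: reagent in the second phase; everything else is in the first
- charges count per volume of the first phase; a concentration in a rate is the amount of a species over the volume of its own phase; every rate counts per litre of the first phase
- run time (flask): 2.5 h

First guess: the second phase empties at the partition-scaled constant 1.45 × 10⁻⁴ s⁻¹, which leaves 27.1% of its charge at 2.5 h. What does the crossed reagent buy? Compare rates at one moment. The target step and decomposition are both first order in reagent in the reaction phase, so its concentration cancels from their ratio. That leaves the capture ratio, starting material converted per reagent decomposed, which is the target step's constant times the starting material over the decomposition constant, a selectivity factor: 0.792 at the start. It drifts down as starting material falls. So 44.2% of the reagent spent on these two steps forms product, and the first guess converts 35.4%.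

But crossing is reversible. Reagent in the reaction phase returns at 2.9 × 10⁻⁴ s⁻¹ and, counting decomposition and the target step at the starting charge, is lost at 3.58 × 10⁻⁴ s⁻¹, so 44.8% of what enters goes back, and the net drain is 8.01 × 10⁻⁵ s⁻¹. That leaves 0.0471 M in the second phase and about 0.0105 M standing in the reaction phase, so 0.0392 M is spent and 19.7% converted, an estimate that holds the share at its starting value.

And the product isomerises: its relaxation half-life, 0.391 h, is shorter than the run. With a steady feed, target keeps 51.2% of the product, so I commit to 10.1%. Doubling the charge nearly doubles that, while doubling the coefficient raises the drain to 1.11 × 10⁻⁴ s⁻¹, 1.38 times the old one, so I choose south-east.

The forecast puts target lower than my figure, at 9%, chooses south-east and gives 10.5% after south-west, saying “Doubling the reagent nearly doubles conversion”.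

The simulation gives 9.09% of target, south-east as the best change (gaining 6.9 percentage points, against 1.6 points for south-west) and 10.7% after south-west.

In this flask, at 0.819 h, decomposition uses reagent 1.3 times as fast as the target step. The capture ratio, 0.792 at the start and 0.649 with the starting material left at 2.50 h, brackets the turnover of the target step over the decomposed reagent up to that time, 0.718. For the neighbour charged with 0.035 M of starting material, the ratio runs from 0.315 to 0.251. Its computed target and isomer together, over its decomposed reagent at 2.50 h, come to 0.282, with target at 10.3% of that neighbour's own charge.

The numbers belong to no real substance; the run is a simulation.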